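**Plan**
- Retrosynthesis: the C10–C11 CH2–CH2 bond of the acyl chain is first re-read as a C=C and cut by cross-metathesis; the ester C–O bond is cut second, leaving undec-10-enoic acid, 2-phenylethanol and 1-dodecene.
- Enabling feature: the acyl chain C1–C21 is unbranched and fully saturated, so an alkene placed at C10=C11 leaves no trace after hydrogenation; the only ring, the phenyl of the OCH2CH2Ph group, takes no part.
- Forward: the phenethyl ester is made first, the chain is then joined at C10/C11 (10 carbons from the undecenoate, 11 from dodecene), and the alkene is saturated last; no ring is formed.
- Stereochemistry: the target has no stereocentre; the E/Z geometry of the junction alkene is transient and is removed by the hydrogenation.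

Key step: step 2

Assumption: the cross-metathesis product is expected as an E/Z mixture with E predominant; it is named and drawn as the E isomer, and since both isomers give the same saturated ester the geometry is of no consequence.

Step 1
Reactants: 1 undec-10-enoic acid; 2 2-phenylethanol
Product: 3 2-phenylethyl undec-10-enoate
Conditions: 1 (1.1 equiv), 2 (1.0 equiv), p-TsOH·H2O (5 mol %), toluene, reflux, Dean–Stark trap; aq. NaHCO3 wash
Reagents that add atoms: none
Why: Fischer esterification of an unhindered acid with a primary alcohol, driven to completion by azeotropic removal of water; the isolated terminal alkene should not be touched by catalytic sulfonic acid in toluene, and the small excess of acid is removed by the bicarbonate wash.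

Step 2
Reactants: 3 2-phenylethyl undec-10-enoate; 4 1-dodecene
Product: 5 2-phenylethyl (E)-heneicos-10-enoate
Conditions: 4 (3 equiv), (H2IMes)(PCy3)Cl2Ru=CHPh (second-generation Grubbs catalyst, 2 mol %), 1,4-benzoquinone (10 mol %), CH2Cl2, 40 °C, slow Ar purge; filtration through SiO2, chromatography
Reagents that add atoms: none
Why: Olefin cross-metathesis: the carbene released from (H2IMes)(PCy3)Cl2Ru=CHPh by phosphine loss adds a terminal alkene in a [2+2] step to a ruthenacyclobutane that cycloreverts in the other sense, so that [Ru]=CH2 and [Ru]=CHR carbenes alternately take up 3 and 4 and join C10 of the undecenoate to C2 of dodecene (the C10=C11 bond of the C21 chain) while the two terminal CH2 groups leave as ethylene. The closest known reaction type is the cross-metathesis of two unhindered monosubstituted aliphatic alkenes of similar reactivity, which is well established with this catalyst. No ring is closed and no stereocentre is created; the E geometry drawn is the expected thermodynamic preference reached through secondary metathesis and disappears in step 3. The selectivity needed is cross- over self-metathesis together with retention of the double-bond position: the excess of cheap 4 makes the ester the limiting partner and biases the statistical distribution towards 5, the hydrocarbon from self-metathesis of 4 and the diester from self-metathesis of 3 differ strongly in polarity from 5 and should be removed on silica, and 1,4-benzoquinone intercepts [Ru]–H species that would otherwise migrate the alkene and scramble the chain length. The ester carbonyl lies eight methylene groups away from the alkene and cannot chelate the carbene, and purging ethylene drives the exchange forward.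

Step 3
Reactants: 5 2-phenylethyl (E)-heneicos-10-enoate
Product: 6 2-phenylethyl heneicosanoate
Conditions: H2 (1 atm), 10% Pd/C, EtOAc, rt
Reagents that add atoms: none
Why: Heterogeneous catalytic hydrogenation of an unhindered 1,2-disubstituted alkene; the ester oxygen sits on a homobenzylic rather than a benzylic carbon, so C–O hydrogenolysis is not expected, the phenyl ring should not be reduced at ambient pressure over palladium, and both alkene isomers converge on the same saturated chain.

**Compound list**
1 | undec-10-enoic acid | C=CCCCCCCCCC(=O)O | starting material
2 | 2-phenylethanol | OCCc1ccccc1 | starting material
3 | 2-phenylethyl undec-10-enoate | C=CCCCCCCCCC(=O)OCCc1ccccc1 | intermediate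
4 | 1-dodecene | CCCCCCCCCCC=C | starting material
5 | 2-phenylethyl (E)-heneicos-10-enoate | CCCCCCCCCC/C=C/CCCCCCCCC(=O)OCCc1ccccc1 | intermediate
6 | 2-phenylethyl heneicosanoate (phenylethyl n-heneicosanoate) | CCCCCCCCCCCCCCCCCCCCC(=O)OCCc1ccccc1 | target

Total step count: 3
Longest linear sequence: 3 steps (1 → 3 → 5 → 6)

**Steps most likely to fail**

1. Step 2. Alkylidene exchange may be unselective, with self-metathesis of both partners competing with the cross reaction. Double-bond migration ahead of metathesis may also shift the junction and give chain-length homologues that could not be separated after hydrogenation. Fallback, setting out from 3: ozonolysis (O3, CH2Cl2, −78 °C; then Me2S) should cut the terminal alkene to 2-phenylethyl 10-oxodecanoate F1. Wittig olefination of this aldehyde with the ylide made from commercial undecyltriphenylphosphonium bromide and NaN(SiMe3)2 (THF, −78 °C to rt) should give 2-phenylethyl (Z)-heneicos-10-enoate F2, the chain length being fixed by the two defined fragments. Hydrogenation of this alkene under the conditions of step 3 brings the fallback back to the route at 6.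

2. Step 3. Hydrogen uptake may stall through poisoning of Pd/C by ruthenium carried over from step 2, and forcing the reduction may begin to saturate the phenyl ring; either course would leave a contaminant that is hard to remove from the waxy ester. Fallback, setting out from 1 and 4: cross-metathesis of the free acid 1 with excess 4 under the conditions of step 2 should give (E)-heneicos-10-enoic acid F3. Hydrogenation (H2, 10% Pd/C, EtOAc, rt, or more forcing if needed, no arene being present) should give heneicosanoic acid F4, a crystalline solid that can be purified by recrystallisation. Fischer esterification of this acid with 2 (p-TsOH·H2O, toluene, reflux, Dean–Stark trap) returns to the route at 6.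

3. Step 1. The esterification may stop short at equilibrium, or prolonged heating with acid may move the terminal double bond inward, which would carry isomers into step 2. Fallback, setting out from 1: oxalyl chloride with catalytic DMF (CH2Cl2, 0 °C to rt) should give undec-10-enoyl chloride F5. Irreversible acylation of 2 with this chloride (Et3N, catalytic DMAP, CH2Cl2, 0 °C) returns to the route at 3.

**Further compounds**
F1 | step 2 | 2-phenylethyl 10-oxodecanoate | O=CCCCCCCCCC(=O)OCCc1ccccc1
F2 | step 2 | 2-phenylethyl (Z)-heneicos-10-enoate | CCCCCCCCCC/C=C\CCCCCCCCC(=O)OCCc1ccccc1
F3 | step 3 | (E)-heneicos-10-enoic acid | CCCCCCCCCC/C=C/CCCCCCCCC(=O)O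
F4 | step 3 | heneicosanoic acid | CCCCCCCCCCCCCCCCCCCCC(=O)O
F5 | step 1 | undec-10-enoyl chloride | C=CCCCCCCCCC(=O)Cl
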